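## Retrosynthetic overview

1. The target comes from global desilylation of a protected precursor whose aldehyde is carried as an aryl nitrile; the erythro (7S,8R) arylglycerol ether comes from the threo Evans aldol product by Mitsunobu inversion at C7.
2. The C7–C8 bond is made by a boron glycolate-type aldol between the (S)-4-benzyl-oxazolidinone aryloxyacetyl imide of the dihydrobenzofuran phenol and TIPS-protected vanillin.
3. The dihydrofuran ring is the only ring formed (all three benzene rings are purchased): its C2–O bond is closed by acid-triggered quinone-methide cyclisation of a 1,3-diol, trans to the existing C3 centre.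
4. The C2–C3 bond of that ring is made earlier by an Evans boron aldol between an (R)-4-benzyl-oxazolidinone arylacetyl imide (ring C) and MOM-protected syringaldehyde (ring B).
5. The ring C arylacetic acid comes from 4-hydroxy-3-methoxybenzonitrile by O-allylation, Claisen rearrangement and oxidative cleavage.

Assumption: the SMILES is read as (7S,8R) (erythro; C7 benzylic carbinol, C8 aryloxy carbon, C9 CH2OH) and (2R,3S) (trans) in the dihydrobenzofuran; ring A = guaiacyl ring, ring B = syringyl ring, ring C = benzo ring of the dihydrobenzofuran; TBS = tert-butyldimethylsilyl, TIPS = triisopropylsilyl, MOM = methoxymethyl.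

## Route

Step 1
Reactants: 1 4-hydroxy-3-methoxybenzonitrile; 2 allyl bromide
Product: 3 3-methoxy-4-(prop-2-en-1-yloxy)benzonitrile
Conditions: K2CO3, acetone, reflux
Reagents that add atoms: none
Why: Williamson ether synthesis (SN2) of an acidic phenol on a primary allylic bromide; no stereocentre is involved.

Step 2
Reactants: 3 3-methoxy-4-(prop-2-en-1-yloxy)benzonitrile
Product: 5 4-hydroxy-3-methoxy-5-(prop-2-en-1-yl)benzonitrile, via dienone 4 (not isolated)
Conditions: N,N-diethylaniline, 195 °C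
Reagents that add atoms: none
Why: aromatic Claisen rearrangement ([3,3]-sigmatropic shift) delivers the allyl group to the only free ortho position, and the dienone tautomerises to the phenol.

Step 3
Reactants: 5 4-hydroxy-3-methoxy-5-(prop-2-en-1-yl)benzonitrile
Product: 6 3-methoxy-4-(methoxymethoxy)-5-(prop-2-en-1-yl)benzonitrile
Conditions: MOMCl, i-Pr2NEt, CH2Cl2, 0 °C to rt
Reagents that add atoms: chloromethyl methyl ether, COCCl
Why: O-alkylation of the phenol gives an acetal protecting group that survives oxidation, boron enolates and hydride and is later removed by the same acid that closes the ring.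

Step 4
Reactants: 6 3-methoxy-4-(methoxymethoxy)-5-(prop-2-en-1-yl)benzonitrile
Product: 8 3-methoxy-4-(methoxymethoxy)-5-(2-oxoethyl)benzonitrile, via diol 7 (not isolated)
Conditions: OsO4 (2 mol %), NaIO4, 2,6-lutidine, dioxane/H2O 3:1, rt
Reagents that add atoms: osmium tetroxide, O=[Os](=O)(=O)=O (catalytic oxygen carrier); sodium periodate, [Na+].[O-]I(=O)(=O)=O (terminal oxidant)
Why: Lemieux–Johnson oxidation (dihydroxylation, then periodate glycol cleavage) shortens the allyl group to the arylacetaldehyde without touching nitrile or MOM ether.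

Step 5
Reactants: 8 3-methoxy-4-(methoxymethoxy)-5-(2-oxoethyl)benzonitrile
Product: 9 2-[5-cyano-3-methoxy-2-(methoxymethoxy)phenyl]acetic acid
Conditions: NaClO2, NaH2PO4, 2-methyl-2-butene, t-BuOH/H2O, 0 °C to rt
Reagents that add atoms: sodium chlorite, [Na+].[O-]Cl=O
Why: Pinnick oxidation converts the aldehyde to the acid under buffered conditions, with the alkene scavenging hypochlorous acid.

Step 6
Reactants: 9 2-[5-cyano-3-methoxy-2-(methoxymethoxy)phenyl]acetic acid; 10 (R)-4-benzyl-1,3-oxazolidin-2-one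
Product: 12 (4R)-4-benzyl-3-{2-[5-cyano-3-methoxy-2-(methoxymethoxy)phenyl]acetyl}-1,3-oxazolidin-2-one, via mixed pivalic anhydride 11 (not isolated)
Conditions: PivCl, Et3N, THF, −20 °C; then 10, LiCl, −20 °C to rt
Reagents that add atoms: none
Why: N-acylation through the mixed anhydride occurs at the unhindered arylacetyl carbonyl, and the LiCl/Et3N protocol avoids strong base.

Step 7
Reactants: 13 syringaldehyde (4-hydroxy-3,5-dimethoxybenzaldehyde)
Product: 14 3,5-dimethoxy-4-(methoxymethoxy)benzaldehyde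
Conditions: MOMCl, i-Pr2NEt, CH2Cl2, 0 °C to rt
Reagents that add atoms: chloromethyl methyl ether, COCCl
Why: O-alkylation masks the phenol for the boron aldol with a group cleaved together with the other MOM ether in step 10.

Step 8
Reactants: 12 (4R)-4-benzyl-3-{2-[5-cyano-3-methoxy-2-(methoxymethoxy)phenyl]acetyl}-1,3-oxazolidin-2-one; 14 3,5-dimethoxy-4-(methoxymethoxy)benzaldehyde
Product: 16 (4R)-4-benzyl-3-[(2R,3R)-2-[5-cyano-3-methoxy-2-(methoxymethoxy)phenyl]-3-[3,5-dimethoxy-4-(methoxymethoxy)phenyl]-3-hydroxypropanoyl]-1,3-oxazolidin-2-one, via boron enolate 15 (not isolated)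
Conditions: Bu2BOTf, i-Pr2NEt, CH2Cl2, 0 °C; 14, −78 to 0 °C; then pH 7 buffer, MeOH, 30% H2O2, 0 °C
Reagents that add atoms: none
Why: Evans syn-aldol through the Z-boron enolate and a Zimmerman–Traxler chair, in which the (R)-benzyl auxiliary fixes the α-centre as 2R (the future 3S centre of the dihydrobenzofuran) and the carbinol as 3R (syn, erased in step 10).

Step 9
Reactants: 16 the syn-aldol imide from step 8
Product: 17 3-[(1R,2S)-1-[3,5-dimethoxy-4-(methoxymethoxy)phenyl]-1,3-dihydroxypropan-2-yl]-5-methoxy-4-(methoxymethoxy)benzonitrile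
Conditions: LiBH4, MeOH (2 equiv), THF, 0 °C; then H2O
Reagents that add atoms: none
Why: reductive cleavage of the N-acyl oxazolidinone at the exocyclic carbonyl gives the primary alcohol without epimerising the benzylic α-centre or reducing the nitrile (the descriptor changes to 2S only through CIP priorities).

Step 10
Reactants: 17 the bis-MOM 1,3-diol from step 9
Product: 20 (2R,3S)-2-(4-hydroxy-3,5-dimethoxyphenyl)-3-(hydroxymethyl)-7-methoxy-2,3-dihydro-1-benzofuran-5-carbonitrile, via bisphenol triol 18 (not isolated), via quinone methide 19 (not isolated)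
Conditions: 3 M aq. HCl/THF 1:3 (0.02 M), 50 °C
Reagents that add atoms: none
Why: acetal hydrolysis frees both phenols, the para-hydroxybenzylic alcohol ionises to a para-quinone methide (SN1-type), and 5-ring oxa-1,6-addition of the ring C phenol places the aryl group trans to the CH2OH at the untouched C3 centre, setting C2 as R under thermodynamic and kinetic control.

Step 11
Reactants: 20 the phenolic dihydrobenzofuran from step 10; 21 ethyl bromoacetate
Product: 22 ethyl 2-{4-[(2R,3S)-5-cyano-3-(hydroxymethyl)-7-methoxy-2,3-dihydro-1-benzofuran-2-yl]-2,6-dimethoxyphenoxy}acetate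
Conditions: K2CO3, acetone, 40 °C
Reagents that add atoms: none
Why: Williamson O-alkylation, in which only the phenol is deprotonated by carbonate, so the primary alcohol is left alone.

Step 12
Reactants: 22 the hydroxy ester from step 11
Product: 23 ethyl 2-{4-[(2R,3S)-3-{[(tert-butyldimethylsilyl)oxy]methyl}-5-cyano-7-methoxy-2,3-dihydro-1-benzofuran-2-yl]-2,6-dimethoxyphenoxy}acetate
Conditions: TBSCl, imidazole, DMF, rt
Reagents that add atoms: tert-butyldimethylsilyl chloride, CC(C)(C)[Si](C)(C)Cl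
Why: silylation of the primary alcohol protects it from the acylation, enolisation and Mitsunobu steps that follow.

Step 13
Reactants: 23 the silylated ethyl ester from step 12
Product: 24 2-{4-[(2R,3S)-3-{[(tert-butyldimethylsilyl)oxy]methyl}-5-cyano-7-methoxy-2,3-dihydro-1-benzofuran-2-yl]-2,6-dimethoxyphenoxy}acetic acid
Conditions: LiOH·H2O, THF/H2O 3:1, 0 °C to rt; then 1 M HCl to pH 3, 0 °C
Reagents that add atoms: lithium hydroxide, [Li+].[OH-]
Why: saponification of the activated aryloxyacetate is fast at room temperature, where aryl nitrile and primary TBS ether are stable.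

Step 14
Reactants: 24 the aryloxyacetic acid from step 13; 25 (S)-4-benzyl-1,3-oxazolidin-2-one
Product: 27 (4S)-4-benzyl-3-(2-{4-[(2R,3S)-3-{[(tert-butyldimethylsilyl)oxy]methyl}-5-cyano-7-methoxy-2,3-dihydro-1-benzofuran-2-yl]-2,6-dimethoxyphenoxy}acetyl)-1,3-oxazolidin-2-one, via mixed pivalic anhydride 26 (not isolated)
Conditions: PivCl, Et3N, THF, −20 °C; then 25, LiCl, −20 °C to rt
Reagents that add atoms: none
Why: mixed-anhydride N-acylation installs the auxiliary that will control C8.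

Step 15
Reactants: 28 vanillin (4-hydroxy-3-methoxybenzaldehyde)
Product: 29 3-methoxy-4-[(triisopropylsilyl)oxy]benzaldehyde
Conditions: TIPSCl, imidazole, DMF, rt
Reagents that add atoms: triisopropylsilyl chloride, CC(C)[Si](Cl)(C(C)C)C(C)C
Why: silylation gives a base-tolerant aryl silyl ether that can be removed at the end with fluoride in the presence of the aldehyde.

Step 16
Reactants: 27 the aryloxyacetyl imide from step 14; 29 3-methoxy-4-[(triisopropylsilyl)oxy]benzaldehyde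
Product: 31 (4S)-4-benzyl-3-[(2S,3R)-2-{4-[(2R,3S)-3-{[(tert-butyldimethylsilyl)oxy]methyl}-5-cyano-7-methoxy-2,3-dihydro-1-benzofuran-2-yl]-2,6-dimethoxyphenoxy}-3-hydroxy-3-{3-methoxy-4-[(triisopropylsilyl)oxy]phenyl}propanoyl]-1,3-oxazolidin-2-one, via boron enolate 30 (not isolated)
Conditions: Bu2BOTf (1.5 equiv), i-Pr2NEt, CH2Cl2, −78 to 0 °C; 29, −78 to 0 °C; then pH 7 buffer, MeOH, 30% H2O2, 0 °C
Reagents that add atoms: none
Why: Evans syn-aldol of the Z-boron glycolate enolate through a Zimmerman–Traxler chair, in which the (S)-benzyl auxiliary sets the aryloxy centre in the target's C8 configuration (2S here, 8R after reduction) and the carbinol as 3R, the threo relationship to be corrected in step 19.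

Step 17
Reactants: 31 the syn-aldol imide from step 16
Product: 32 (2R,3S)-3-{[(tert-butyldimethylsilyl)oxy]methyl}-2-(4-{[(1R,2R)-1,3-dihydroxy-1-{3-methoxy-4-[(triisopropylsilyl)oxy]phenyl}propan-2-yl]oxy}-3,5-dimethoxyphenyl)-7-methoxy-2,3-dihydro-1-benzofuran-5-carbonitrile
Conditions: LiBH4, MeOH (2 equiv), THF, 0 °C; then H2O
Reagents that add atoms: none
Why: reductive removal of the auxiliary gives the threo 1,3-diol with both new centres intact, leaving nitrile and silyl ethers untouched.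

Step 18
Reactants: 32 the threo diol from step 17
Product: 33 the C9 mono-TBS ether, (2R,3S)-3-{[(tert-butyldimethylsilyl)oxy]methyl}-2-(4-{[(1R,2R)-3-[(tert-butyldimethylsilyl)oxy]-1-hydroxy-1-{3-methoxy-4-[(triisopropylsilyl)oxy]phenyl}propan-2-yl]oxy}-3,5-dimethoxyphenyl)-7-methoxy-2,3-dihydro-1-benzofuran-5-carbonitrile
Conditions: TBSCl (1.1 equiv), imidazole, CH2Cl2, 0 °C
Reagents that add atoms: tert-butyldimethylsilyl chloride, CC(C)(C)[Si](C)(C)Cl
Why: chemoselective silylation of the primary over the hindered secondary benzylic alcohol leaves only the C7 hydroxyl free.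

Step 19
Reactants: 33 the threo secondary alcohol from step 18
Product: 34 the (1S,2R) 4-nitrobenzoate, (1S,2R)-3-[(tert-butyldimethylsilyl)oxy]-2-{4-[(2R,3S)-3-{[(tert-butyldimethylsilyl)oxy]methyl}-5-cyano-7-methoxy-2,3-dihydro-1-benzofuran-2-yl]-2,6-dimethoxyphenoxy}-1-{3-methoxy-4-[(triisopropylsilyl)oxy]phenyl}propyl 4-nitrobenzoate
Conditions: 4-O2NC6H4CO2H, PPh3, DIAD, toluene, −20 °C to rt
Reagents that add atoms: 4-nitrobenzoic acid, OC(=O)c1ccc(cc1)[N+](=O)[O-]
Why: Mitsunobu reaction, in which SN2 displacement of the alkoxyphosphonium by the carboxylate inverts C7 from R to S (threo to erythro), with ionisation disfavoured by the non-polar solvent, low temperature and the adjacent electron-withdrawing aryloxy group.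

Step 20
Reactants: 34 the inverted 4-nitrobenzoate from step 19
Product: 35 the erythro alcohol, (2R,3S)-3-{[(tert-butyldimethylsilyl)oxy]methyl}-2-(4-{[(1S,2R)-3-[(tert-butyldimethylsilyl)oxy]-1-hydroxy-1-{3-methoxy-4-[(triisopropylsilyl)oxy]phenyl}propan-2-yl]oxy}-3,5-dimethoxyphenyl)-7-methoxy-2,3-dihydro-1-benzofuran-5-carbonitrile
Conditions: K2CO3 (0.3 equiv), MeOH/THF 2:1, 0 °C
Reagents that add atoms: none
Why: transesterification (methanolysis) of the activated nitrobenzoate occurs at the acyl carbon, so the inverted C7–O bond is retained, and it is fast enough at 0 °C to spare the aryl TIPS ether.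

Step 21
Reactants: 35 the erythro alcohol nitrile from step 20
Product: 37 the aldehyde, (2R,3S)-3-{[(tert-butyldimethylsilyl)oxy]methyl}-2-(4-{[(1S,2R)-3-[(tert-butyldimethylsilyl)oxy]-1-hydroxy-1-{3-methoxy-4-[(triisopropylsilyl)oxy]phenyl}propan-2-yl]oxy}-3,5-dimethoxyphenyl)-7-methoxy-2,3-dihydro-1-benzofuran-5-carbaldehyde, via aldimine 36 (not isolated)
Conditions: i-Bu2AlH (DIBAL-H, 3.5 equiv), CH2Cl2, −78 to −30 °C; then 1 M aq. HCl, 0 °C, 15 min
Reagents that add atoms: water, O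
Why: partial reduction of the nitrile by one hydride gives an N-aluminio aldimine that resists further reduction and hydrolyses on work-up to the aldehyde, the free alcohol being only deprotonated.

Step 22
Reactants: 37 the tris-silylated aldehyde from step 21
Product: 38 (2R,3S)-2-(4-{[(1S,2R)-1,3-dihydroxy-1-(4-hydroxy-3-methoxyphenyl)propan-2-yl]oxy}-3,5-dimethoxyphenyl)-3-(hydroxymethyl)-7-methoxy-2,3-dihydro-1-benzofuran-5-carbaldehyde (CID53356209)
Conditions: Bu4NF (TBAF, 4 equiv), AcOH (4 equiv), THF, 0 °C to rt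
Reagents that add atoms: none
Why: fluoride-mediated desilylation removes the aryl TIPS and both primary TBS ethers, and the acetic acid buffer keeps the phenol and aldehyde away from strongly basic conditions, so no stereocentre is touched.

## Compound list

1 | 4-hydroxy-3-methoxybenzonitrile | N#Cc1ccc(O)c(OC)c1 | starting material
2 | allyl bromide (3-bromoprop-1-ene) | C=CCBr | starting material
3 | 3-methoxy-4-(prop-2-en-1-yloxy)benzonitrile | N#Cc1ccc(OCC=C)c(OC)c1 | intermediate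
4 | 5-methoxy-4-oxo-3-(prop-2-en-1-yl)cyclohexa-1,5-diene-1-carbonitrile (Claisen dienone, racemic) | N#CC1=CC(CC=C)C(=O)C(OC)=C1 | intermediate
5 | 4-hydroxy-3-methoxy-5-(prop-2-en-1-yl)benzonitrile | N#Cc1cc(CC=C)c(O)c(OC)c1 | intermediate
6 | 3-methoxy-4-(methoxymethoxy)-5-(prop-2-en-1-yl)benzonitrile | N#Cc1cc(CC=C)c(OCOC)c(OC)c1 | intermediate
7 | 3-(2,3-dihydroxypropyl)-5-methoxy-4-(methoxymethoxy)benzonitrile (racemic) | N#Cc1cc(CC(O)CO)c(OCOC)c(OC)c1 | intermediate
8 | 3-methoxy-4-(methoxymethoxy)-5-(2-oxoethyl)benzonitrile | N#Cc1cc(CC=O)c(OCOC)c(OC)c1 | intermediate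
9 | 2-[5-cyano-3-methoxy-2-(methoxymethoxy)phenyl]acetic acid | N#Cc1cc(CC(=O)O)c(OCOC)c(OC)c1 | intermediate
10 | (R)-4-benzyl-1,3-oxazolidin-2-one | O=C1N[C@H](Cc2ccccc2)CO1 | starting material
11 | 2-[5-cyano-3-methoxy-2-(methoxymethoxy)phenyl]acetic 2,2-dimethylpropanoic anhydride | CC(C)(C)C(=O)OC(=O)Cc1cc(C#N)cc(OC)c1OCOC | intermediate
12 | (4R)-4-benzyl-3-{2-[5-cyano-3-methoxy-2-(methoxymethoxy)phenyl]acetyl}-1,3-oxazolidin-2-one | N#Cc1cc(CC(=O)N2[C@H](Cc3ccccc3)COC2=O)c(OCOC)c(OC)c1 | intermediate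
13 | syringaldehyde (4-hydroxy-3,5-dimethoxybenzaldehyde) | COc1cc(C=O)cc(OC)c1O | starting material
14 | 3,5-dimethoxy-4-(methoxymethoxy)benzaldehyde | COCOc1c(OC)cc(C=O)cc1OC | intermediate
15 | (Z)-O-dibutylboryl enolate of 12 | CCCCB(CCCC)O/C(=C\c1cc(C#N)cc(OC)c1OCOC)N1[C@H](Cc2ccccc2)COC1=O | intermediate
16 | (4R)-4-benzyl-3-[(2R,3R)-2-[5-cyano-3-methoxy-2-(methoxymethoxy)phenyl]-3-[3,5-dimethoxy-4-(methoxymethoxy)phenyl]-3-hydroxypropanoyl]-1,3-oxazolidin-2-one | COCOc1c(OC)cc(cc1OC)[C@H](O)[C@H](C(=O)N1[C@H](Cc2ccccc2)COC1=O)c1cc(C#N)cc(OC)c1OCOC | intermediate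
17 | 3-[(1R,2S)-1-[3,5-dimethoxy-4-(methoxymethoxy)phenyl]-1,3-dihydroxypropan-2-yl]-5-methoxy-4-(methoxymethoxy)benzonitrile | COCOc1c(OC)cc(cc1OC)[C@H](O)[C@H](CO)c1cc(C#N)cc(OC)c1OCOC | intermediate
18 | 4-hydroxy-3-[(1R,2S)-1,3-dihydroxy-1-(4-hydroxy-3,5-dimethoxyphenyl)propan-2-yl]-5-methoxybenzonitrile | COc1cc(cc(OC)c1O)[C@H](O)[C@H](CO)c1cc(C#N)cc(OC)c1O | intermediate
19 | 4-hydroxy-3-[(2S)-1-hydroxy-3-(3,5-dimethoxy-4-oxocyclohexa-2,5-dien-1-ylidene)propan-2-yl]-5-methoxybenzonitrile (para-quinone methide, protonated on oxygen in the acidic medium) | COC1=CC(=C[C@H](CO)c2cc(C#N)cc(OC)c2O)C=C(OC)C1=O | intermediate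
20 | (2R,3S)-2-(4-hydroxy-3,5-dimethoxyphenyl)-3-(hydroxymethyl)-7-methoxy-2,3-dihydro-1-benzofuran-5-carbonitrile | COc1cc(cc(OC)c1O)[C@@H]1Oc2c(OC)cc(C#N)cc2[C@H]1CO | intermediate
21 | ethyl bromoacetate | CCOC(=O)CBr | starting material
22 | ethyl 2-{4-[(2R,3S)-5-cyano-3-(hydroxymethyl)-7-methoxy-2,3-dihydro-1-benzofuran-2-yl]-2,6-dimethoxyphenoxy}acetate | CCOC(=O)COc1c(OC)cc(cc1OC)[C@@H]1Oc2c(OC)cc(C#N)cc2[C@H]1CO | intermediate
23 | ethyl 2-{4-[(2R,3S)-3-{[(tert-butyldimethylsilyl)oxy]methyl}-5-cyano-7-methoxy-2,3-dihydro-1-benzofuran-2-yl]-2,6-dimethoxyphenoxy}acetate | CCOC(=O)COc1c(OC)cc(cc1OC)[C@@H]1Oc2c(OC)cc(C#N)cc2[C@H]1CO[Si](C)(C)C(C)(C)C | intermediate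
24 | 2-{4-[(2R,3S)-3-{[(tert-butyldimethylsilyl)oxy]methyl}-5-cyano-7-methoxy-2,3-dihydro-1-benzofuran-2-yl]-2,6-dimethoxyphenoxy}acetic acid | OC(=O)COc1c(OC)cc(cc1OC)[C@@H]1Oc2c(OC)cc(C#N)cc2[C@H]1CO[Si](C)(C)C(C)(C)C | intermediate
25 | (S)-4-benzyl-1,3-oxazolidin-2-one | O=C1N[C@@H](Cc2ccccc2)CO1 | starting material
26 | mixed anhydride of 24 and 2,2-dimethylpropanoic acid | CC(C)(C)C(=O)OC(=O)COc1c(OC)cc(cc1OC)[C@@H]1Oc2c(OC)cc(C#N)cc2[C@H]1CO[Si](C)(C)C(C)(C)C | intermediate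
27 | (4S)-4-benzyl-3-(2-{4-[(2R,3S)-3-{[(tert-butyldimethylsilyl)oxy]methyl}-5-cyano-7-methoxy-2,3-dihydro-1-benzofuran-2-yl]-2,6-dimethoxyphenoxy}acetyl)-1,3-oxazolidin-2-one | O=C(COc1c(OC)cc(cc1OC)[C@@H]1Oc2c(OC)cc(C#N)cc2[C@H]1CO[Si](C)(C)C(C)(C)C)N1[C@@H](Cc2ccccc2)COC1=O | intermediate
28 | vanillin (4-hydroxy-3-methoxybenzaldehyde) | COc1cc(C=O)ccc1O | starting material
29 | 3-methoxy-4-[(triisopropylsilyl)oxy]benzaldehyde | COc1cc(C=O)ccc1O[Si](C(C)C)(C(C)C)C(C)C | intermediate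
30 | (Z)-O-dibutylboryl enolate of 27 | CCCCB(CCCC)O/C(=C\Oc1c(OC)cc(cc1OC)[C@@H]1Oc2c(OC)cc(C#N)cc2[C@H]1CO[Si](C)(C)C(C)(C)C)N1[C@@H](Cc2ccccc2)COC1=O | intermediate
31 | (4S)-4-benzyl-3-[(2S,3R)-2-{4-[(2R,3S)-3-{[(tert-butyldimethylsilyl)oxy]methyl}-5-cyano-7-methoxy-2,3-dihydro-1-benzofuran-2-yl]-2,6-dimethoxyphenoxy}-3-hydroxy-3-{3-methoxy-4-[(triisopropylsilyl)oxy]phenyl}propanoyl]-1,3-oxazolidin-2-one | COc1cc(ccc1O[Si](C(C)C)(C(C)C)C(C)C)[C@@H](O)[C@@H](C(=O)N1[C@@H](Cc2ccccc2)COC1=O)Oc1c(OC)cc(cc1OC)[C@@H]1Oc2c(OC)cc(C#N)cc2[C@H]1CO[Si](C)(C)C(C)(C)C | intermediate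
32 | (2R,3S)-3-{[(tert-butyldimethylsilyl)oxy]methyl}-2-(4-{[(1R,2R)-1,3-dihydroxy-1-{3-methoxy-4-[(triisopropylsilyl)oxy]phenyl}propan-2-yl]oxy}-3,5-dimethoxyphenyl)-7-methoxy-2,3-dihydro-1-benzofuran-5-carbonitrile (threo) | COc1cc(ccc1O[Si](C(C)C)(C(C)C)C(C)C)[C@@H](O)[C@@H](CO)Oc1c(OC)cc(cc1OC)[C@@H]1Oc2c(OC)cc(C#N)cc2[C@H]1CO[Si](C)(C)C(C)(C)C | intermediate
33 | (2R,3S)-3-{[(tert-butyldimethylsilyl)oxy]methyl}-2-(4-{[(1R,2R)-3-[(tert-butyldimethylsilyl)oxy]-1-hydroxy-1-{3-methoxy-4-[(triisopropylsilyl)oxy]phenyl}propan-2-yl]oxy}-3,5-dimethoxyphenyl)-7-methoxy-2,3-dihydro-1-benzofuran-5-carbonitrile | COc1cc(ccc1O[Si](C(C)C)(C(C)C)C(C)C)[C@@H](O)[C@@H](CO[Si](C)(C)C(C)(C)C)Oc1c(OC)cc(cc1OC)[C@@H]1Oc2c(OC)cc(C#N)cc2[C@H]1CO[Si](C)(C)C(C)(C)C | intermediate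
34 | (1S,2R)-3-[(tert-butyldimethylsilyl)oxy]-2-{4-[(2R,3S)-3-{[(tert-butyldimethylsilyl)oxy]methyl}-5-cyano-7-methoxy-2,3-dihydro-1-benzofuran-2-yl]-2,6-dimethoxyphenoxy}-1-{3-methoxy-4-[(triisopropylsilyl)oxy]phenyl}propyl 4-nitrobenzoate | COc1cc(ccc1O[Si](C(C)C)(C(C)C)C(C)C)[C@H](OC(=O)c1ccc(cc1)[N+](=O)[O-])[C@@H](CO[Si](C)(C)C(C)(C)C)Oc1c(OC)cc(cc1OC)[C@@H]1Oc2c(OC)cc(C#N)cc2[C@H]1CO[Si](C)(C)C(C)(C)C | intermediate
35 | (2R,3S)-3-{[(tert-butyldimethylsilyl)oxy]methyl}-2-(4-{[(1S,2R)-3-[(tert-butyldimethylsilyl)oxy]-1-hydroxy-1-{3-methoxy-4-[(triisopropylsilyl)oxy]phenyl}propan-2-yl]oxy}-3,5-dimethoxyphenyl)-7-methoxy-2,3-dihydro-1-benzofuran-5-carbonitrile (erythro) | COc1cc(ccc1O[Si](C(C)C)(C(C)C)C(C)C)[C@H](O)[C@@H](CO[Si](C)(C)C(C)(C)C)Oc1c(OC)cc(cc1OC)[C@@H]1Oc2c(OC)cc(C#N)cc2[C@H]1CO[Si](C)(C)C(C)(C)C | intermediate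
36 | the 5-(iminomethyl) analogue of 35 (aldimine, N-aluminated in the flask) | COc1cc(ccc1O[Si](C(C)C)(C(C)C)C(C)C)[C@H](O)[C@@H](CO[Si](C)(C)C(C)(C)C)Oc1c(OC)cc(cc1OC)[C@@H]1Oc2c(OC)cc(C=N)cc2[C@H]1CO[Si](C)(C)C(C)(C)C | intermediate
37 | (2R,3S)-3-{[(tert-butyldimethylsilyl)oxy]methyl}-2-(4-{[(1S,2R)-3-[(tert-butyldimethylsilyl)oxy]-1-hydroxy-1-{3-methoxy-4-[(triisopropylsilyl)oxy]phenyl}propan-2-yl]oxy}-3,5-dimethoxyphenyl)-7-methoxy-2,3-dihydro-1-benzofuran-5-carbaldehyde | COc1cc(ccc1O[Si](C(C)C)(C(C)C)C(C)C)[C@H](O)[C@@H](CO[Si](C)(C)C(C)(C)C)Oc1c(OC)cc(cc1OC)[C@@H]1Oc2c(OC)cc(C=O)cc2[C@H]1CO[Si](C)(C)C(C)(C)C | intermediate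
38 | (2R,3S)-2-(4-{[(1S,2R)-1,3-dihydroxy-1-(4-hydroxy-3-methoxyphenyl)propan-2-yl]oxy}-3,5-dimethoxyphenyl)-3-(hydroxymethyl)-7-methoxy-2,3-dihydro-1-benzofuran-5-carbaldehyde | COc1cc(ccc1O)[C@H](O)[C@@H](CO)Oc1c(OC)cc(cc1OC)[C@@H]1Oc2c(OC)cc(C=O)cc2[C@H]1CO | target

## Step count and risks

Total steps: 22. Longest linear sequence: 20 steps (steps 1–6, 8–14 and 16–22); steps 7 and 15 are one-step side branches.

The three steps most likely to fail:

**Step 10 (acid-triggered MOM removal and cyclisation).** The risks are incomplete ring closure in the aqueous medium, intermolecular capture of the benzylic cation by the electron-rich ring B, and formaldehyde side reactions. The fallback sets out from 17 and comes back at 20. Compound 17 is treated with HCl in methanol (1.25 M, 40 °C), where the MOM groups leave as volatile dimethoxymethane and the benzylic hydroxyl is exchanged for methoxy. This gives the isolable bisphenol benzylic methyl ether 4-hydroxy-3-[(2S)-3-hydroxy-1-(4-hydroxy-3,5-dimethoxyphenyl)-1-methoxypropan-2-yl]-5-methoxybenzonitrile F1, as both epimers at the ether carbon, which is of no consequence. Purified F1 is then ionised in a non-nucleophilic medium (BF3·OEt2, CH2Cl2, −20 °C, high dilution). Loss of methanol gives the same cation with no competing external nucleophile, and the ring C phenol closes to 20 trans to the unchanged C3 centre.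

**Step 16 (glycolate boron aldol on the advanced, hindered, nitrile-bearing imide).** The risks are low conversion or an eroded syn ratio. The fallback sets out from 24 and comes back at 32. Acid 24 is coupled (EDC·HCl, DMAP, CH2Cl2) with purchased (S)-4-benzyl-1,3-thiazolidine-2-thione to give the N-acyl thiazolidinethione (4S)-4-benzyl-3-(2-{4-[(2R,3S)-3-{[(tert-butyldimethylsilyl)oxy]methyl}-5-cyano-7-methoxy-2,3-dihydro-1-benzofuran-2-yl]-2,6-dimethoxyphenoxy}acetyl)-1,3-thiazolidine-2-thione F2. Its chlorotitanium enolate (TiCl4, i-Pr2NEt, N-methyl-2-pyrrolidone, CH2Cl2, −78 to 0 °C) adds to 29 in the same facial sense to give the (2S,3R) syn-aldol thiazolidinethione F3. NaBH4 in THF/H2O then cleaves the easily displaced auxiliary and delivers diol 32 directly.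

**Step 19 (Mitsunobu inversion at an electron-rich benzylic carbinol).** The risks are partial ionisation, which would erode the erythro:threo ratio, and elimination. The fallback sets out from 33 and comes back at 35, bypassing 34. Alcohol 33 is oxidised with Dess–Martin periodinane (NaHCO3, CH2Cl2, 0 °C) to the (2R)-configured α-aryloxy ketone (2R,3S)-3-{[(tert-butyldimethylsilyl)oxy]methyl}-2-(4-{[(2R)-3-[(tert-butyldimethylsilyl)oxy]-1-{3-methoxy-4-[(triisopropylsilyl)oxy]phenyl}-1-oxopropan-2-yl]oxy}-3,5-dimethoxyphenyl)-7-methoxy-2,3-dihydro-1-benzofuran-5-carbonitrile F4. Chelation-controlled reduction (Zn(BH4)2, Et2O, −30 °C; Cram-chelate delivery of hydride across the ketone and α-aryloxy oxygens) gives the anti, that is erythro, alcohol 35. The small amount of threo isomer 33 is separated and recycled.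

## Further compounds

F1 | step 10 | 4-hydroxy-3-[(2S)-3-hydroxy-1-(4-hydroxy-3,5-dimethoxyphenyl)-1-methoxypropan-2-yl]-5-methoxybenzonitrile (both epimers at C1) | COC(c1cc(OC)c(O)c(OC)c1)[C@H](CO)c1cc(C#N)cc(OC)c1O
F2 | step 16 | (4S)-4-benzyl-3-(2-{4-[(2R,3S)-3-{[(tert-butyldimethylsilyl)oxy]methyl}-5-cyano-7-methoxy-2,3-dihydro-1-benzofuran-2-yl]-2,6-dimethoxyphenoxy}acetyl)-1,3-thiazolidine-2-thione | O=C(COc1c(OC)cc(cc1OC)[C@@H]1Oc2c(OC)cc(C#N)cc2[C@H]1CO[Si](C)(C)C(C)(C)C)N1[C@@H](Cc2ccccc2)CSC1=S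
F3 | step 16 | (4S)-4-benzyl-3-[(2S,3R)-2-{4-[(2R,3S)-3-{[(tert-butyldimethylsilyl)oxy]methyl}-5-cyano-7-methoxy-2,3-dihydro-1-benzofuran-2-yl]-2,6-dimethoxyphenoxy}-3-hydroxy-3-{3-methoxy-4-[(triisopropylsilyl)oxy]phenyl}propanoyl]-1,3-thiazolidine-2-thione | COc1cc(ccc1O[Si](C(C)C)(C(C)C)C(C)C)[C@@H](O)[C@@H](C(=O)N1[C@@H](Cc2ccccc2)CSC1=S)Oc1c(OC)cc(cc1OC)[C@@H]1Oc2c(OC)cc(C#N)cc2[C@H]1CO[Si](C)(C)C(C)(C)C
F4 | step 19 | (2R,3S)-3-{[(tert-butyldimethylsilyl)oxy]methyl}-2-(4-{[(2R)-3-[(tert-butyldimethylsilyl)oxy]-1-{3-methoxy-4-[(triisopropylsilyl)oxy]phenyl}-1-oxopropan-2-yl]oxy}-3,5-dimethoxyphenyl)-7-methoxy-2,3-dihydro-1-benzofuran-5-carbonitrile | COc1cc(ccc1O[Si](C(C)C)(C(C)C)C(C)C)C(=O)[C@@H](CO[Si](C)(C)C(C)(C)C)Oc1c(OC)cc(cc1OC)[C@@H]1Oc2c(OC)cc(C#N)cc2[C@H]1CO[Si](C)(C)C(C)(C)C
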